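**Retrosynthetic overview** (ring atoms in benzofuran numbering: O1, C2, C3, C3a, C4, C5, C6, C7, C7a)

1. Target ⇐ O‑methylation of the tertiary C5 alcohol, so that C5 becomes the α‑carbon of an α‑hydroxy acid.
2. Key disconnection C4–C5 and C6–C7: the six‑membered ring is a vinylogous ester (C6=O, C7=C7a–O1), i.e. a masked C6/C7a 1,3‑diketone with an oxygenated quaternary C5 next to C6. C5–C6 is therefore a glycolate unit (enolate of a 2‑tert‑butyl‑1,3‑dioxolan‑4‑one, whose acetal carbon fixes C5) and C4=C3a–C7a(=O)–C7H3 a β‑alkoxyvinyl methyl ketone, joined by a Michael addition–elimination/Claisen (4+2) annulation.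
3. Enabling feature: O1 is 1,3‑related through C3a to both C4 and C7a, so the enone is used as a 4‑acetyl‑2,3‑dihydrofuran with O1 on C4 (leaving group), and O1 later re‑closes on C7a. Ring order: temporary dihydrofuran (O1–C4), then the six‑membered carbocycle, then the final dihydrofuran (O1–C7a).
4. Acetyl‑dihydrofuran ⇐ C‑acylation of the 2,3‑dihydrofuran ⇐ cycloisomerisation of the anti homopropargylic alcohol ⇐ Marshall propargylation of veratraldehyde (C3 from bought (S)‑but‑3‑yn‑2‑ol, C2 relayed anti).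
5. Dioxolanone ⇐ pivalaldehyde acetal of (R)‑2‑hydroxypent‑4‑enoic acid ⇐ D‑allylglycine.

Key step: step 8

Remark on the chemistry: the target is read as (2R,3R,5S), with aryl trans to 3‑methyl and 5‑methoxy cis to 3‑methyl. Compound 14 is drawn as the diketone although it should exist as enol tautomers, and allenylzinc 4 is drawn as the monomeric ethylzinc species.

**Step 1**
Reactants: 1 (S)‑but‑3‑yn‑2‑ol
Product: 2 (S)‑but‑3‑yn‑2‑yl methanesulfonate
Conditions: MsCl, Et3N, CH2Cl2, −78 → 0 °C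
Reagents that add atoms: methanesulfonyl chloride CS(=O)(=O)Cl
Why: O‑sulfonylation of the secondary propargylic alcohol leaves the C–O bond intact, so the (S) configuration is kept.

**Step 2**
Reactants: 2 (S)‑but‑3‑yn‑2‑yl methanesulfonate, 3 3,4‑dimethoxybenzaldehyde
Product: 5 (1R,2R)‑1‑(3,4‑dimethoxyphenyl)‑2‑methylbut‑3‑yn‑1‑ol, via allenylzinc reagent 4 (not isolated)
Conditions: Pd(OAc)2 (5 mol %), PPh3 (5 mol %), Et2Zn (3 equiv), THF, −78 → −20 °C
Reagents that add atoms: none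
Why: Marshall propargylation, in which zerovalent palladium ionises 2 anti to the mesylate, transmetalation with Et2Zn gives allenylzinc 4, and its cyclic SE2' addition to 3 forms the C2–C3 bond with net inversion at the bought carbinol carbon (it becomes C3, R) and anti placement of the new carbinol centre (C2, R) through the chair‑like transition state.

**Step 3**
Reactants: 5 (1R,2R)‑1‑(3,4‑dimethoxyphenyl)‑2‑methylbut‑3‑yn‑1‑ol
Product: 6 (2R,3R)‑2‑(3,4‑dimethoxyphenyl)‑3‑methyl‑2,3‑dihydrofuran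
Conditions: Mo(CO)6 (30 mol %), Me3NO (30 mol %), Et3N, Et2O, 23 °C
Reagents that add atoms: none
Why: Endo‑selective alkynol cycloisomerisation, in which the terminal alkyne rearranges on molybdenum to a vinylidene whose metal‑bound carbon is attacked by the hydroxyl group to give the five‑membered enol ether without involving either stereocentre.

**Step 4**
Reactants: 6 (2R,3R)‑2‑(3,4‑dimethoxyphenyl)‑3‑methyl‑2,3‑dihydrofuran
Product: 7 2,2,2‑trichloro‑1‑[(4R,5R)‑5‑(3,4‑dimethoxyphenyl)‑4‑methyl‑4,5‑dihydrofuran‑3‑yl]ethan‑1‑one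
Conditions: Cl3CCOCl (1.3 equiv), pyridine, CH2Cl2, 0 → 23 °C
Reagents that add atoms: trichloroacetyl chloride O=C(Cl)C(Cl)(Cl)Cl
Why: C‑acylation of an enol ether, in which the trichloroacetylpyridinium ion attacks the nucleophilic β‑carbon and loss of HCl restores the now push–pull C=C bond, while the veratryl ring stays inert in the absence of a Lewis acid.

**Step 5**
Reactants: 7 2,2,2‑trichloro‑1‑[(4R,5R)‑5‑(3,4‑dimethoxyphenyl)‑4‑methyl‑4,5‑dihydrofuran‑3‑yl]ethan‑1‑one
Product: 8 1‑[(4R,5R)‑5‑(3,4‑dimethoxyphenyl)‑4‑methyl‑4,5‑dihydrofuran‑3‑yl]ethan‑1‑one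
Conditions: Zn, AcOH, TMEDA, EtOH, 0 → 23 °C
Reagents that add atoms: none
Why: Stepwise reductive dechlorination of the α‑chloro ketone through zinc enolates protonated by AcOH (the method used for dichlorocyclobutanones), which should leave the vinylogous ester and both stereocentres untouched.

**Step 6**
Reactants: 9 (R)‑2‑aminopent‑4‑enoic acid (D‑allylglycine)
Product: 10 (R)‑2‑hydroxypent‑4‑enoic acid
Conditions: NaNO2, 1 M H2SO4, H2O, 0 → 23 °C
Reagents that add atoms: water O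
Why: Diazotisation of the α‑amino acid with replacement of N2 by water under retention (double inversion through the α‑lactone), so the (R) centre is kept.

**Step 7**
Reactants: 10 (R)‑2‑hydroxypent‑4‑enoic acid
Product: 11 (2R,5R)‑2‑tert‑butyl‑5‑(prop‑2‑en‑1‑yl)‑1,3‑dioxolan‑4‑one
Conditions: t‑BuCHO, TsOH·H2O (cat.), H2SO4 (cat.), pentane, reflux (Dean–Stark); chromatography
Reagents that add atoms: pivalaldehyde CC(C)(C)C=O
Why: Acetalisation of an α‑hydroxy acid for self‑regeneration of stereocentres, in which reversible acid catalysis favours the cis‑2,5‑disubstituted dioxolanone so that the existing carbinol centre sets the new acetal carbon (R), the minor trans isomer being removed by chromatography.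

**Step 8**
Reactants: 11 (2R,5R)‑2‑tert‑butyl‑5‑(prop‑2‑en‑1‑yl)‑1,3‑dioxolan‑4‑one, 8 1‑[(4R,5R)‑5‑(3,4‑dimethoxyphenyl)‑4‑methyl‑4,5‑dihydrofuran‑3‑yl]ethan‑1‑one
Product: 15 (2R,3R,5S)‑2‑(3,4‑dimethoxyphenyl)‑5‑hydroxy‑3‑methyl‑5‑(prop‑2‑en‑1‑yl)‑2,3‑dihydro‑1‑benzofuran‑6(5H)‑one, via dioxolanone lithium enolate 12 (not isolated), via ring‑opened enone alkoxide 13 (not isolated), via hydroxy dione 14 (not isolated)
Conditions: LiN(iPr)2 (1.1 equiv), THF–DMPU, −78 °C; add 8, −78 → 0 °C; then 1 M HCl, 23 °C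
Reagents that add atoms: none
Why: Proposed new method: the lithium enolate 12 adds through its face anti to the tert‑butyl group to C4 of the β‑alkoxyvinyl ketone 8 (bond C4–C5), the ketone enolate so formed expels the ring oxygen O1 (retro‑oxa‑Michael opening of the temporary dihydrofuran, 13), the alkoxide relays a proton from the acetyl methyl group C7, and the new enolate attacks the dioxolanone carbonyl C6 (bond C6–C7) with loss of pivalaldehyde to give 14, which on acidification closes O1 onto the C7a carbonyl and dehydrates to the vinylogous ester 15. The closest known reaction types are the Michael–Claisen (4+2) annulation of ester enolates with methyl vinyl ketones (the dimedone synthesis), the conjugate additions of 2‑tert‑butyl‑1,3‑dioxolan‑4‑one enolates, and the C‑acylation of ketone enolates by such dioxolanones; their merger with a β‑alkoxy leaving group in one flask is the new element. The six‑membered ring closes by a 6‑(enolendo)‑exo‑trig Claisen condensation and the final dihydrofuran by a 5‑exo‑trig hemiketalisation at C7a followed by loss of water. C5 is the only new stereocentre and is fixed by the acetal carbon of 11 (allyl stays cis to tert‑butyl and C4 enters trans), whereas C2 and C3 are carried through unchanged because the O1–C2 bond is never broken. The step needs 1,4‑ instead of 1,2‑addition and a cis relation of C5 and the acetyl group across C3a=C4: the hindered, fully substituted enolate, the reversibility of the 1,2‑adduct and of the oxa‑Michael opening on warming, and the fact that only the cis isomer can undergo the irreversible Claisen closure should secure both. The use of about one equivalent of base leaves the C5 oxygen protonated next to the diketonate, which keeps the 1,5‑diene C3a=C4–C5–allyl away from an anionic oxy‑Cope shift.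

**Step 9**
Reactants: 15 (2R,3R,5S)‑2‑(3,4‑dimethoxyphenyl)‑5‑hydroxy‑3‑methyl‑5‑(prop‑2‑en‑1‑yl)‑2,3‑dihydro‑1‑benzofuran‑6(5H)‑one
Product: 16 (2R,3R,5S)‑2‑(3,4‑dimethoxyphenyl)‑5‑methoxy‑3‑methyl‑5‑(prop‑2‑en‑1‑yl)‑2,3‑dihydro‑1‑benzofuran‑6(5H)‑one
Conditions: LiN(SiMe3)2 (1.05 equiv), THF, −78 °C; MeOTf (1.2 equiv), −78 → −30 °C
Reagents that add atoms: methyl trifluoromethanesulfonate COS(=O)(=O)C(F)(F)F
Why: Williamson methylation of the tertiary lithium alkoxide with the hard electrophile MeOTf, in which the lithium counter‑ion and the low temperature should hold back the anionic oxy‑Cope shift of the allyl group and no stereocentre is touched.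

**Compound list**

1 | (S)‑but‑3‑yn‑2‑ol | C#C[C@H](C)O | starting material
2 | (S)‑but‑3‑yn‑2‑yl methanesulfonate | C#C[C@H](C)OS(C)(=O)=O | intermediate
3 | 3,4‑dimethoxybenzaldehyde (veratraldehyde) | COc1ccc(C=O)cc1OC | starting material
4 | (aR)‑(buta‑1,2‑dien‑1‑yl)(ethyl)zinc | CC[Zn]C=[C@]=CC | intermediate (not isolated)
5 | (1R,2R)‑1‑(3,4‑dimethoxyphenyl)‑2‑methylbut‑3‑yn‑1‑ol | O[C@@H](c1ccc(OC)c(OC)c1)[C@@H](C#C)C | intermediate
6 | (2R,3R)‑2‑(3,4‑dimethoxyphenyl)‑3‑methyl‑2,3‑dihydrofuran | C1=CO[C@@H](c2ccc(OC)c(OC)c2)[C@@H]1C | intermediate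
7 | 2,2,2‑trichloro‑1‑[(4R,5R)‑5‑(3,4‑dimethoxyphenyl)‑4‑methyl‑4,5‑dihydrofuran‑3‑yl]ethan‑1‑one | ClC(Cl)(Cl)C(=O)C1=CO[C@@H](c2ccc(OC)c(OC)c2)[C@@H]1C | intermediate
8 | 1‑[(4R,5R)‑5‑(3,4‑dimethoxyphenyl)‑4‑methyl‑4,5‑dihydrofuran‑3‑yl]ethan‑1‑one | CC(=O)C1=CO[C@@H](c2ccc(OC)c(OC)c2)[C@@H]1C | intermediate
9 | (R)‑2‑aminopent‑4‑enoic acid (D‑allylglycine) | C=CC[C@@H](N)C(=O)O | starting material
10 | (R)‑2‑hydroxypent‑4‑enoic acid | C=CC[C@@H](O)C(=O)O | intermediate
11 | (2R,5R)‑2‑tert‑butyl‑5‑(prop‑2‑en‑1‑yl)‑1,3‑dioxolan‑4‑one | C=CC[C@H]1O[C@@H](C(C)(C)C)OC1=O | intermediate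
12 | lithium (2R)‑2‑tert‑butyl‑5‑(prop‑2‑en‑1‑yl)‑1,3‑dioxol‑4‑olate | [Li+].[O-]C1=C(CC=C)O[C@@H](C(C)(C)C)O1 | intermediate (not isolated)
13 | (2R,5S)‑2‑tert‑butyl‑5‑[(1Z,3R,4R)‑2‑acetyl‑4‑(3,4‑dimethoxyphenyl)‑3‑methyl‑4‑oxidobut‑1‑en‑1‑yl]‑5‑(prop‑2‑en‑1‑yl)‑1,3‑dioxolan‑4‑one, lithium salt | [Li+].C=CC[C@@]1(/C=C(\C(C)=O)[C@@H](C)[C@@H]([O-])c2ccc(OC)c(OC)c2)O[C@@H](C(C)(C)C)OC1=O | intermediate (not isolated)
14 | (6S)‑4‑[(1R,2R)‑1‑(3,4‑dimethoxyphenyl)‑1‑hydroxypropan‑2‑yl]‑6‑hydroxy‑6‑(prop‑2‑en‑1‑yl)cyclohex‑4‑ene‑1,3‑dione | C=CC[C@]1(O)C=C(C(=O)CC1=O)[C@@H](C)[C@@H](O)c1ccc(OC)c(OC)c1 | intermediate (not isolated)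
15 | (2R,3R,5S)‑2‑(3,4‑dimethoxyphenyl)‑5‑hydroxy‑3‑methyl‑5‑(prop‑2‑en‑1‑yl)‑2,3‑dihydro‑1‑benzofuran‑6(5H)‑one | C=CC[C@]1(O)C=C2C(=CC1=O)O[C@@H](c1ccc(OC)c(OC)c1)[C@@H]2C | intermediate
16 | (2R,3R,5S)‑2‑(3,4‑dimethoxyphenyl)‑5‑methoxy‑3‑methyl‑5‑(prop‑2‑en‑1‑yl)‑2,3‑dihydro‑1‑benzofuran‑6(5H)‑one | C=CC[C@]1(OC)C=C2C(=CC1=O)O[C@@H](c1ccc(OC)c(OC)c1)[C@@H]2C | target

**Step count and risks**

Total steps: 9. Longest linear sequence: 7 (steps 1, 2, 3, 4, 5, 8, 9).

Steps most likely to fail, riskiest first: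

1. Step 8 (proposed new method). What may go wrong: kinetic 1,2‑addition of enolate 12 to the acetyl carbonyl, or proton transfer from the acetyl methyl group to 12, followed by thermal decomposition of the enolate before the reversible steps reach the annulation. The fallback sets out from 11 and 8 and comes back at 15, replacing the anionic one‑flask cascade by Lewis‑acid activation in separate known operations. Compound 11 is converted (LiN(iPr)2, Me3SiCl, THF, −78 °C) into its silyl ketene acetal, (2R)‑2‑tert‑butyl‑5‑(prop‑2‑en‑1‑yl)‑4‑(trimethylsilyloxy)‑1,3‑dioxole F1. Ketone 8 is activated with Me3SiOTf (CH2Cl2, −78 °C) as its siloxy‑oxocarbenium ion and captured by F1 in a Mukaiyama–Michael addition anti to the tert‑butyl group. Aqueous work‑up should give (2R,5S)‑5‑[(4R,5R)‑3‑acetyl‑5‑(3,4‑dimethoxyphenyl)‑4‑methyloxolan‑2‑yl]‑2‑tert‑butyl‑5‑(prop‑2‑en‑1‑yl)‑1,3‑dioxolan‑4‑one F2 (epimer mixture at the two new oxolane carbons, both lost later). Treatment of F2 with LiN(SiMe3)2 (THF, −78 → 0 °C: β‑elimination of O1, then Dieckmann closure) and then 1 M HCl should deliver 15.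

2. Step 9. What may go wrong: anionic oxy‑Cope migration of the allyl group from C5 to C3a in the alkoxide, or competing methylation at the vinylogous ester carbonyl oxygen. The fallback sets out from 8 and comes back at 16, carrying the methyl ether from the start instead of methylating late. The lithium enolate of racemic methyl 2‑methoxypent‑4‑enoate F3 (from methyl methoxyacetate and allyl bromide) is used in place of 12 under the step 8 protocol. Addition–elimination and Claisen closure with loss of methanol should give 4‑[(1R,2R)‑1‑(3,4‑dimethoxyphenyl)‑1‑hydroxypropan‑2‑yl]‑6‑methoxy‑6‑(prop‑2‑en‑1‑yl)cyclohex‑4‑ene‑1,3‑dione F4 as a C5 epimer mixture. Acid then closes the dihydrofuran, and 16 is separated by chromatography from its diastereomer, the (2R,3R,5R) epimer F5. No auxiliary controls C5 in this variant.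

3. Step 5. What may go wrong: hydrolytic opening of the β‑acyl enol ether in the acidic medium, or incomplete dechlorination. The fallback sets out from 6 and comes back at 8, building the acetyl group by formylation and methyl addition instead of reduction. Vilsmeier–Haack formylation of 6 (POCl3, DMF, 0 °C; aqueous NaOAc) should give (4R,5R)‑5‑(3,4‑dimethoxyphenyl)‑4‑methyl‑4,5‑dihydrofuran‑3‑carbaldehyde F6. Addition of MeMgBr (THF, −78 °C) gives 1‑[(4R,5R)‑5‑(3,4‑dimethoxyphenyl)‑4‑methyl‑4,5‑dihydrofuran‑3‑yl]ethan‑1‑ol F7 (carbinol epimers), which is oxidised at once with MnO2 (CH2Cl2, 23 °C) to 8.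

**Further compounds**

F1 | step 8 | (2R)‑2‑tert‑butyl‑5‑(prop‑2‑en‑1‑yl)‑4‑(trimethylsilyloxy)‑1,3‑dioxole | C=CCC1=C(O[Si](C)(C)C)O[C@H](C(C)(C)C)O1
F2 | step 8 | (2R,5S)‑5‑[(4R,5R)‑3‑acetyl‑5‑(3,4‑dimethoxyphenyl)‑4‑methyloxolan‑2‑yl]‑2‑tert‑butyl‑5‑(prop‑2‑en‑1‑yl)‑1,3‑dioxolan‑4‑one | C=CC[C@@]1(C2O[C@@H](c3ccc(OC)c(OC)c3)[C@H](C)C2C(C)=O)O[C@@H](C(C)(C)C)OC1=O
F3 | step 9 | methyl 2‑methoxypent‑4‑enoate (racemic) | C=CCC(OC)C(=O)OC
F4 | step 9 | 4‑[(1R,2R)‑1‑(3,4‑dimethoxyphenyl)‑1‑hydroxypropan‑2‑yl]‑6‑methoxy‑6‑(prop‑2‑en‑1‑yl)cyclohex‑4‑ene‑1,3‑dione (C6 epimers) | C=CCC1(OC)C=C(C(=O)CC1=O)[C@@H](C)[C@@H](O)c1ccc(OC)c(OC)c1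
F5 | step 9 | (2R,3R,5R)‑2‑(3,4‑dimethoxyphenyl)‑5‑methoxy‑3‑methyl‑5‑(prop‑2‑en‑1‑yl)‑2,3‑dihydro‑1‑benzofuran‑6(5H)‑one | C=CC[C@@]1(OC)C=C2C(=CC1=O)O[C@@H](c1ccc(OC)c(OC)c1)[C@@H]2C
F6 | step 5 | (4R,5R)‑5‑(3,4‑dimethoxyphenyl)‑4‑methyl‑4,5‑dihydrofuran‑3‑carbaldehyde | O=CC1=CO[C@@H](c2ccc(OC)c(OC)c2)[C@@H]1C
F7 | step 5 | 1‑[(4R,5R)‑5‑(3,4‑dimethoxyphenyl)‑4‑methyl‑4,5‑dihydrofuran‑3‑yl]ethan‑1‑ol (carbinol epimers) | CC(O)C1=CO[C@@H](c2ccc(OC)c(OC)c2)[C@@H]1C
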